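(The numbers in the tables were generated by integration from invented constants, and the scatter is random.)

Choosing the equivalents of X starts from one ratio: how fast Q takes X compared with L.

| flask | L | X | remark | time |
|---|---|---|---|---|
| Monday's | 0.026 M | 0.026 M | the very flask that is asked about, followed so far |  |
| Tuesday's | 0.026 M | 0.052 M | run made earlier |  |
| flask | 0.026 M | 0.0260 M |  | 4.0 d |

| run | time / h | Q / % | J / % |
|---|---|---|---|
| Monday's | 1.33 | 84.5 | 1.8 |
| Monday's | 2.50 | 88.5 | 1.1 |
| Monday's | 5.00 | 91.1 | 2.0 |
| Monday's | 10.0 | 91.8 | 2.4 |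
| Monday's | 15.0 | 92.0 | 2.4 |
| Tuesday's | 8.00 | 59.7 | 26.0 |
| Tuesday's | 15.0 | 44.3 | 35.5 |
| Tuesday's | 25.0 | 31.7 | 43.1 |
| Tuesday's | 30.0 | 30.4 | 45.6 |
| Tuesday's | 40.0 | 23.9 | 48.2 |

(readings scatter by 0.5 percentage points)

- equivalents of X to L, everything else as given, that leave most Q at 4.0 d
- the amount of Q then, in percent of the L charged
- the amount of Q with the amounts as given

- candidate steps: L + X -> Q; X + Q <-> J; J <-> Z

1. Rung L + X. Monday's first reading, neglecting Z, leaves 1/[L] growing at 4.74 /h, with [L] as a fraction of the charge. At equal charges, L halves in 0.211 h.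
2. Rung J and Z, its speed not read here. Tuesday's first reading comes 37.9 times the half-life above into the run, so L is taken as reacted there and the unseen part as Z. Z per J then reads 0.550 at 8.00 h and 0.579 at 40.0 h, so Z keeps pace with J.
3. Rung X + Q. With L taken as reacted on Tuesday, [X] equals [Q], so 1/[Q], with [Q] as a fraction of L's charge, grows at 0.0832 /h. That is a half-life of 8.33 h with [X] held at the charge of the asked flask, far longer than L's. The 4.0 d hold 11.5 of these, so in the asked flask the length of the run gives Q no protection; the charge of X is the setting left to choose.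
4. The ratio. The selectivity factor r, the rate constant of Q's uptake of X over that of L, reads 0.0176. With the way back left out, competition gives [Q] = ([L]^r − [L])/(1 − r), both as fractions of L's charge.
5. My reckoning. Monday's Q is flat within the scatter by 15.0 h. Taking [X] as near zero there, each J or Z leaves one L unreacted, so Q falls short of the charge by two parts and [L] is 4.00%. The rule then gives 92.1% for Q, before any reversal. Q peaks near [L] = 1.63%, at 93.0% and 1.04 equiv.
6. The forecast says 92.4%, and 93.4% at 1.03 equiv, adding that “Slow J reversal adds about 0.3 by 96 h”.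

The flask gives 93.3%, and 94.1% at 1.03 equiv.

    L + X → Q (k = 0.0560 /M/s)
    X + Q ⇌ J (K = 1400 /M, k = 9.10 × 10⁻⁴ /M/s)
    J ⇌ Z (K = 0.570, k = 8.10 × 10⁻⁴ /s)

After 0.400 d the flask holds L 4.03% and Q 92.4%, with X at 0.492% of its charge. For that L, r gives Q 92.1%. The neighbour charged with 0.016 M of X ends with L 38.9%, for which r gives J and Z together 0.581%; that flask holds 0.466%.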